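**Plan**

1. Numbering used throughout (germacrane type): ring C1–C10 with C1=C10 (Z, methyl C14 on C10), C2–O-angelate, C4(C15H2OAc)=C5, C6–O (lactone), C7, C8–OH, C9H2; lactone C11(=C13H2)–C12(=O)–O–C6.
2. Cuts: C8 carbinol ← C8 ketone ← 8-epi alcohol; ten-membered ring at C7–C8 (allylchromium + aldehyde), which turns the α-methylene lactone back into a 3-(bromomethyl)butenolide; butenolide at C7=C11 (RCM) and O–C12 (ester); then C4–C15 (Stille), C5–C6 (alkynylation), C2–C3 (propargylation), C10–C14 (cuprate).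
3. Enabling feature: the homoallylic alcohol C13=C11–C7–C8–OH, whose allyl part (C13, C11, C7) sits on the γ-lactone ring (O–C12–C11–C7–C6). This is the retron of a 2-carbonylallylation, so the lactone itself, as its C7=C11 butenolide carrying Br on C13, is the allyl donor and C8 is the aldehyde.
4. Forward order: linear chain growth C8→C2 (Z-enal), C3–C5 (alkyne), C6/C7 (enynol), C15; the butenolide ring is closed first (RCM), the ten-membered ring last (intramolecular Cr(II) allylation); C8 is then reset by oxidation/reduction.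
5. Stereochemistry: C2 from phosphoric-acid-catalysed propargylation; C6 from Zn-ProPhenol alkynylation; C7 from attack anti to the C5 chain on the butenolide; C8 from (S)-CBS reduction. The 1(10)-Z geometry comes from syn-carbocupration; the C4=C5 geometry from trans-hydrosilylation, iododesilylation and Stille coupling (the last two with retention); the angelate from a non-isomerising Yamaguchi esterification.

Key step: step 16

Remark: the facial sense of the two catalyst-controlled additions (steps 5 and 7) is assigned by analogy with simple aldehydes; should either prove reversed, the antipodal catalyst is used.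

**Step 1**
Reactants: 1 tert-butyl(but-3-yn-1-yloxy)dimethylsilane
Product: 3 methyl 5-((tert-butyldimethylsilyl)oxy)pent-2-ynoate, via lithium acetylide 2 (not isolated)
Conditions: n-BuLi, THF, −78 °C; then ClCO2Me, −78 → 0 °C
Reagents that add atoms: methyl chloroformate, COC(=O)Cl
Why: Deprotonation of the terminal alkyne and C-acylation of the lithium acetylide with a chloroformate (acetylide acylation) gives the ynoate, the silyl ether being inert.

**Step 2**
Reactants: 3 methyl 5-((tert-butyldimethylsilyl)oxy)pent-2-ynoate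
Product: 4 methyl (Z)-5-((tert-butyldimethylsilyl)oxy)-3-methylpent-2-enoate
Conditions: Me2CuLi (from MeLi, CuI), THF, −78 °C; MeOH then aq NH4Cl at −78 °C
Reagents that add atoms: lithium dimethylcuprate, [Li+].C[Cu-]C
Why: Conjugate addition of the Gilman cuprate to the ynoate is a syn-carbocupration, and protonation at −78 °C before the alkenylcopper can equilibrate puts H cis to the new methyl, so that C9 and the ester carbon (C2) end up cis (the 1(10)-Z geometry).

**Step 3**
Reactants: 4 methyl (Z)-5-((tert-butyldimethylsilyl)oxy)-3-methylpent-2-enoate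
Product: 5 (Z)-5-((tert-butyldimethylsilyl)oxy)-3-methylpent-2-en-1-ol
Conditions: DIBAL-H (2.2 equiv), CH2Cl2, −78 °C; Rochelle salt work-up
Reagents that add atoms: none
Why: DIBAL-H 1,2-reduction of the enoate gives the allylic alcohol without touching the trisubstituted alkene or the silyl ether.

**Step 4**
Reactants: 5 (Z)-5-((tert-butyldimethylsilyl)oxy)-3-methylpent-2-en-1-ol
Product: 6 (Z)-5-((tert-butyldimethylsilyl)oxy)-3-methylpent-2-enal
Conditions: TEMPO (10 mol%), PhI(OAc)2, CH2Cl2, rt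
Reagents that add atoms: none
Why: The TEMPO/PhI(OAc)2 oxidation of allylic alcohols is near-neutral and should give the Z-enal without Z/E isomerisation.

**Step 5**
Reactants: 6 (Z)-5-((tert-butyldimethylsilyl)oxy)-3-methylpent-2-enal
Product: 8 (4S,5Z)-8-((tert-butyldimethylsilyl)oxy)-6-methyloct-5-en-1-yn-4-ol, via homopropargyl pinacol borate 7 (not isolated)
Conditions: allenylboronic acid pinacol ester, (S)-TRIP phosphoric acid (5 mol%), 4 Å MS, toluene, −20 °C; aqueous work-up
Reagents that add atoms: allenylboronic acid pinacol ester, C=C=CB1OC(C)(C)C(C)(C)O1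
Why: Chiral-phosphoric-acid-catalysed propargylboration (SE2′ through a closed six-membered transition state with the acid bound to the boronate) adds 1,2 to the enal, and the catalyst is expected to set the S carbinol at C2.

**Step 6**
Reactants: 8 (4S,5Z)-8-((tert-butyldimethylsilyl)oxy)-6-methyloct-5-en-1-yn-4-ol; 9 angelic acid
Product: 10 (4S,5Z)-8-((tert-butyldimethylsilyl)oxy)-6-methyloct-5-en-1-yn-4-yl (Z)-2-methylbut-2-enoate
Conditions: 9, 2,4,6-trichlorobenzoyl chloride, Et3N, toluene, rt; then 8, 80 °C (no DMAP)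
Reagents that add atoms: none
Why: Yamaguchi esterification through the mixed trichlorobenzoic anhydride without DMAP acylates the secondary alcohol with retention and is the standard way to install an angelate without Z→E isomerisation to the tiglate.

**Step 7**
Reactants: 10 (4S,5Z)-8-((tert-butyldimethylsilyl)oxy)-6-methyloct-5-en-1-yn-4-yl (Z)-2-methylbut-2-enoate; 11 (E)-but-2-enal
Product: 12 (2E,4S,8S,9Z)-12-((tert-butyldimethylsilyl)oxy)-4-hydroxy-10-methyldodeca-2,9-dien-5-yn-8-yl (Z)-2-methylbut-2-enoate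
Conditions: Me2Zn (3 equiv), (R,R)-ProPhenol (20 mol%), Ph3PO (40 mol%), toluene, 0–4 °C; then 11
Reagents that add atoms: none
Why: Zn-ProPhenol-catalysed asymmetric alkynylation adds the alkynylzinc 1,2 to the enal inside the dinuclear zinc pocket, which should set the C6 carbinol (S descriptor at this stage), while the esters and silyl ether tolerate Me2Zn.

**Step 8**
Reactants: 12 (2E,4S,8S,9Z)-12-((tert-butyldimethylsilyl)oxy)-4-hydroxy-10-methyldodeca-2,9-dien-5-yn-8-yl (Z)-2-methylbut-2-enoate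
Product: 13 (2E,4S,5Z,8S,9Z)-12-((tert-butyldimethylsilyl)oxy)-4-hydroxy-10-methyl-6-(triethylsilyl)dodeca-2,5,9-trien-8-yl (Z)-2-methylbut-2-enoate
Conditions: Et3SiH, [Cp*Ru(MeCN)3]PF6 (2 mol%), CH2Cl2, 0 °C → rt
Reagents that add atoms: triethylsilane, CC[SiH](CC)CC
Why: Cationic-ruthenium-catalysed trans-hydrosilylation of the internal propargylic alcohol adds H and Si anti with silicon on the carbon distal to the free hydroxyl (C4), giving the vinylsilane with Si cis to C6, the esterified homopropargylic oxygen being a much weaker director.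

**Step 9**
Reactants: 13 (2E,4S,5Z,8S,9Z)-12-((tert-butyldimethylsilyl)oxy)-4-hydroxy-10-methyl-6-(triethylsilyl)dodeca-2,5,9-trien-8-yl (Z)-2-methylbut-2-enoate
Product: 14 (2E,4S,5Z,8S,9Z)-12-((tert-butyldimethylsilyl)oxy)-4-hydroxy-6-iodo-10-methyldodeca-2,5,9-trien-8-yl (Z)-2-methylbut-2-enoate
Conditions: N-iodosuccinimide (1.2 equiv), 2,6-lutidine, (CF3)2CHOH, 0 °C, short reaction time
Reagents that add atoms: N-iodosuccinimide, O=C1CCC(=O)N1I
Why: Ipso-iododesilylation of the vinylsilane (β-silyl cation, retention of geometry) should be much faster than iodination of the other, less nucleophilic alkenes and gives the vinyl iodide with I cis to C6.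

**Step 10**
Reactants: 14 (2E,4S,5Z,8S,9Z)-12-((tert-butyldimethylsilyl)oxy)-4-hydroxy-6-iodo-10-methyldodeca-2,5,9-trien-8-yl (Z)-2-methylbut-2-enoate
Product: 15 (2E,4S,5Z,8S,9Z)-12-((tert-butyldimethylsilyl)oxy)-4-hydroxy-6-(hydroxymethyl)-10-methyldodeca-2,5,9-trien-8-yl (Z)-2-methylbut-2-enoate
Conditions: Bu3SnCH2OH (1.5 equiv), Pd2(dba)3 (5 mol%), AsPh3 (20 mol%), NMP, 50 °C
Reagents that add atoms: (tributylstannyl)methanol, CCCC[Sn](CCCC)(CCCC)CO
Why: Stille hydroxymethylation of the vinyl iodide proceeds with retention of olefin geometry and so places C15 cis to C6, the weakly donating arsine ligand speeding transmetalation and disfavouring ionisation of the allylic angelate.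

**Step 11**
Reactants: 15 (2E,4S,5Z,8S,9Z)-12-((tert-butyldimethylsilyl)oxy)-4-hydroxy-6-(hydroxymethyl)-10-methyldodeca-2,5,9-trien-8-yl (Z)-2-methylbut-2-enoate
Product: 16 (2E,4S,5Z,8S,9Z)-6-(acetoxymethyl)-12-((tert-butyldimethylsilyl)oxy)-4-hydroxy-10-methyldodeca-2,5,9-trien-8-yl (Z)-2-methylbut-2-enoate
Conditions: AcCl (1.05 equiv), 2,4,6-collidine, CH2Cl2, −78 °C
Reagents that add atoms: acetyl chloride, CC(=O)Cl
Why: Kinetically selective acylation at −78 °C acetylates the primary allylic hydroxyl in preference to the hindered secondary bis-allylic one.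

**Step 12**
Reactants: 16 (2E,4S,5Z,8S,9Z)-6-(acetoxymethyl)-12-((tert-butyldimethylsilyl)oxy)-4-hydroxy-10-methyldodeca-2,5,9-trien-8-yl (Z)-2-methylbut-2-enoate; 17 2-(bromomethyl)acrylic acid
Product: 18 (2E,4S,5Z,8S,9Z)-6-(acetoxymethyl)-12-((tert-butyldimethylsilyl)oxy)-10-methyl-8-(((Z)-2-methylbut-2-enoyl)oxy)dodeca-2,5,9-trien-4-yl 2-(bromomethyl)acrylate
Conditions: 17 (1.5 equiv), DCC (1.5 equiv), DMAP (5 mol%), CH2Cl2, −20 → 0 °C
Reagents that add atoms: none
Why: Steglich carbodiimide esterification acylates the remaining secondary alcohol with retention at C6, with DMAP kept catalytic and the temperature low to avoid SN2′ attack on the allylic bromide.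

**Step 13**
Reactants: 18 (2E,4S,5Z,8S,9Z)-6-(acetoxymethyl)-12-((tert-butyldimethylsilyl)oxy)-10-methyl-8-(((Z)-2-methylbut-2-enoyl)oxy)dodeca-2,5,9-trien-4-yl 2-(bromomethyl)acrylate
Product: 19 (1Z,4S,5Z)-2-(acetoxymethyl)-1-((2R)-4-(bromomethyl)-5-oxo-2,5-dihydrofuran-2-yl)-8-((tert-butyldimethylsilyl)oxy)-6-methylocta-1,5-dien-4-yl (Z)-2-methylbut-2-enoate
Conditions: Grubbs second-generation catalyst (10 mol%), CH2Cl2 (5 mM), 40 °C
Reagents that add atoms: none
Why: Ring-closing metathesis initiates at the propenyl group and closes onto the 1,1-disubstituted acrylate to give the butenolide with loss of propene, the trisubstituted alkenes and the angelate being inert and C6 untouched (its descriptor changes from S to R by priority only).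

**Step 14**
Reactants: 19 (1Z,4S,5Z)-2-(acetoxymethyl)-1-((2R)-4-(bromomethyl)-5-oxo-2,5-dihydrofuran-2-yl)-8-((tert-butyldimethylsilyl)oxy)-6-methylocta-1,5-dien-4-yl (Z)-2-methylbut-2-enoate
Product: 20 (1Z,4S,5Z)-2-(acetoxymethyl)-1-((2R)-4-(bromomethyl)-5-oxo-2,5-dihydrofuran-2-yl)-8-hydroxy-6-methylocta-1,5-dien-4-yl (Z)-2-methylbut-2-enoate
Conditions: 48% aq HF, MeCN, 0 °C
Reagents that add atoms: none
Why: Acidic fluoride desilylation cleaves the primary TBS ether under non-basic conditions that the esters, the allylic bromide and the base-sensitive γ-stereocentre of the butenolide should tolerate.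

**Step 15**
Reactants: 20 (1Z,4S,5Z)-2-(acetoxymethyl)-1-((2R)-4-(bromomethyl)-5-oxo-2,5-dihydrofuran-2-yl)-8-hydroxy-6-methylocta-1,5-dien-4-yl (Z)-2-methylbut-2-enoate
Product: 21 (1Z,4S,5Z)-2-(acetoxymethyl)-1-((2R)-4-(bromomethyl)-5-oxo-2,5-dihydrofuran-2-yl)-6-methyl-8-oxoocta-1,5-dien-4-yl (Z)-2-methylbut-2-enoate
Conditions: Dess–Martin periodinane, NaHCO3, CH2Cl2, 0 °C → rt; used crude at once
Reagents that add atoms: none
Why: Buffered Dess–Martin oxidation gives the β,γ-unsaturated aldehyde under neutral conditions that should not move the Z-alkene into conjugation.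

**Step 16**
Reactants: 21 (1Z,4S,5Z)-2-(acetoxymethyl)-1-((2R)-4-(bromomethyl)-5-oxo-2,5-dihydrofuran-2-yl)-6-methyl-8-oxoocta-1,5-dien-4-yl (Z)-2-methylbut-2-enoate
Product: 23 (3aR,4S,6Z,8S,10Z,11aR)-10-(acetoxymethyl)-4-hydroxy-6-methyl-3-methylidene-2-oxo-2,3,3a,4,5,8,9,11a-octahydrocyclodeca[b]furan-8-yl (Z)-2-methylbut-2-enoate, via allylchromium(III) dichloride 22 (not isolated)
Conditions: CrCl2 (10 equiv), 4 Å MS, THF, rt; 21 added by syringe pump over ca. 10 h (final ca. 2 mM); aqueous work-up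
Reagents that add atoms: none
Why: Cr(II) reduces the allylic C13–Br bond to the allylchromium(III) species 22, whose γ-terminus C7 adds to the chromium-bound aldehyde C8 through a closed six-membered Zimmerman–Traxler transition state (SE2′), so that the endocyclic C7=C11 bond of the butenolide becomes the exocyclic C11=C13 methylene (Nozaki–Hiyama–Kishi/Barbier carbonyl allylation). The closest known reactions are the intermolecular Cr-, Zn- and In-mediated additions of 3-(bromomethyl)furan-2(5H)-ones to aldehydes and the macrocyclising allylations of aldehydes with 2-(alkoxycarbonyl)allyl bromides. The ten-membered carbocycle is closed by the C7–C8 bond in a 10-exo-trig mode at the carbonyl, the lactone being already in place. C7 is set by C6, because the allyl unit is attacked on the butenolide face anti to the C5 side chain (trans-fused lactone); C8 follows from the chair transition state with the ring-locked allyl geometry (C6 trans to C13) and C9 equatorial, which predicts the 7,8-anti (8S) alcohol, hence the reset in steps 17 and 18. The step needs γ- over α-attack (six-membered versus larger cyclic transition state), ring closure over oligomerisation (slow addition, high dilution) and no isomerisation of the β,γ-unsaturated aldehyde, which the neutral, non-basic Cr(II) medium should secure.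

**Step 17**
Reactants: 23 (3aR,4S,6Z,8S,10Z,11aR)-10-(acetoxymethyl)-4-hydroxy-6-methyl-3-methylidene-2-oxo-2,3,3a,4,5,8,9,11a-octahydrocyclodeca[b]furan-8-yl (Z)-2-methylbut-2-enoate
Product: 24 (3aS,6Z,8S,10Z,11aR)-10-(acetoxymethyl)-6-methyl-3-methylidene-2,4-dioxo-2,3,3a,4,5,8,9,11a-octahydrocyclodeca[b]furan-8-yl (Z)-2-methylbut-2-enoate
Conditions: Dess–Martin periodinane, NaHCO3, CH2Cl2, 0 °C; used crude at once
Reagents that add atoms: none
Why: Dess–Martin oxidation of the secondary alcohol removes the C8 stereocentre (either C8 epimer converges here) under buffered neutral conditions that should limit enolisation towards C7.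

**Step 18**
Reactants: 24 (3aS,6Z,8S,10Z,11aR)-10-(acetoxymethyl)-6-methyl-3-methylidene-2,4-dioxo-2,3,3a,4,5,8,9,11a-octahydrocyclodeca[b]furan-8-yl (Z)-2-methylbut-2-enoate
Product: 25 (3aR,4R,6Z,8S,10Z,11aR)-10-(acetoxymethyl)-4-hydroxy-6-methyl-3-methylidene-2-oxo-2,3,3a,4,5,8,9,11a-octahydrocyclodeca[b]furan-8-yl (Z)-2-methylbut-2-enoate
Conditions: (S)-2-methyl-CBS-oxazaborolidine (0.5 equiv), catecholborane (1.5 equiv), toluene, −78 °C
Reagents that add atoms: none
Why: Corey–Bakshi–Shibata reduction with the (S)-oxazaborolidine (branched C7 as the large, C9H2 as the small substituent) should deliver hydride to the face giving the 8R alcohol, matched with the substrate preference for attack anti to C6 (from the H-7 side), while catecholborane at −78 °C leaves the alkenes and esters untouched.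

**Compound list**

1 | tert-butyl(but-3-yn-1-yloxy)dimethylsilane | C#CCCO[Si](C)(C)C(C)(C)C | starting material
2 | (4-((tert-butyldimethylsilyl)oxy)but-1-yn-1-yl)lithium | [Li]C#CCCO[Si](C)(C)C(C)(C)C | intermediate (not isolated)
3 | methyl 5-((tert-butyldimethylsilyl)oxy)pent-2-ynoate | COC(=O)C#CCCO[Si](C)(C)C(C)(C)C | intermediate
4 | methyl (Z)-5-((tert-butyldimethylsilyl)oxy)-3-methylpent-2-enoate | COC(=O)/C=C(/C)CCO[Si](C)(C)C(C)(C)C | intermediate
5 | (Z)-5-((tert-butyldimethylsilyl)oxy)-3-methylpent-2-en-1-ol | OC/C=C(/C)CCO[Si](C)(C)C(C)(C)C | intermediate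
6 | (Z)-5-((tert-butyldimethylsilyl)oxy)-3-methylpent-2-enal | O=C/C=C(/C)CCO[Si](C)(C)C(C)(C)C | intermediate
7 | 2-(((4S,5Z)-8-((tert-butyldimethylsilyl)oxy)-6-methyloct-5-en-1-yn-4-yl)oxy)-4,4,5,5-tetramethyl-1,3,2-dioxaborolane | C#CC[C@H](OB1OC(C)(C)C(C)(C)O1)/C=C(/C)CCO[Si](C)(C)C(C)(C)C | intermediate (not isolated)
8 | (4S,5Z)-8-((tert-butyldimethylsilyl)oxy)-6-methyloct-5-en-1-yn-4-ol | C#CC[C@H](O)/C=C(/C)CCO[Si](C)(C)C(C)(C)C | intermediate
9 | angelic acid, (Z)-2-methylbut-2-enoic acid | C/C=C(/C)C(=O)O | starting material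
10 | (4S,5Z)-8-((tert-butyldimethylsilyl)oxy)-6-methyloct-5-en-1-yn-4-yl (Z)-2-methylbut-2-enoate | C#CC[C@H](OC(=O)/C(C)=C\C)/C=C(/C)CCO[Si](C)(C)C(C)(C)C | intermediate
11 | (E)-but-2-enal (crotonaldehyde) | C/C=C/C=O | starting material
12 | (2E,4S,8S,9Z)-12-((tert-butyldimethylsilyl)oxy)-4-hydroxy-10-methyldodeca-2,9-dien-5-yn-8-yl (Z)-2-methylbut-2-enoate | C/C=C/[C@H](O)C#CC[C@H](OC(=O)/C(C)=C\C)/C=C(/C)CCO[Si](C)(C)C(C)(C)C | intermediate
13 | (2E,4S,5Z,8S,9Z)-12-((tert-butyldimethylsilyl)oxy)-4-hydroxy-10-methyl-6-(triethylsilyl)dodeca-2,5,9-trien-8-yl (Z)-2-methylbut-2-enoate | C/C=C/[C@H](O)/C=C(\[Si](CC)(CC)CC)C[C@H](OC(=O)/C(C)=C\C)/C=C(/C)CCO[Si](C)(C)C(C)(C)C | intermediate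
14 | (2E,4S,5Z,8S,9Z)-12-((tert-butyldimethylsilyl)oxy)-4-hydroxy-6-iodo-10-methyldodeca-2,5,9-trien-8-yl (Z)-2-methylbut-2-enoate | C/C=C/[C@H](O)/C=C(\I)C[C@H](OC(=O)/C(C)=C\C)/C=C(/C)CCO[Si](C)(C)C(C)(C)C | intermediate
15 | (2E,4S,5Z,8S,9Z)-12-((tert-butyldimethylsilyl)oxy)-4-hydroxy-6-(hydroxymethyl)-10-methyldodeca-2,5,9-trien-8-yl (Z)-2-methylbut-2-enoate | C/C=C/[C@H](O)/C=C(\CO)C[C@H](OC(=O)/C(C)=C\C)/C=C(/C)CCO[Si](C)(C)C(C)(C)C | intermediate
16 | (2E,4S,5Z,8S,9Z)-6-(acetoxymethyl)-12-((tert-butyldimethylsilyl)oxy)-4-hydroxy-10-methyldodeca-2,5,9-trien-8-yl (Z)-2-methylbut-2-enoate | C/C=C/[C@H](O)/C=C(\COC(C)=O)C[C@H](OC(=O)/C(C)=C\C)/C=C(/C)CCO[Si](C)(C)C(C)(C)C | intermediate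
17 | 2-(bromomethyl)acrylic acid | C=C(CBr)C(=O)O | starting material
18 | (2E,4S,5Z,8S,9Z)-6-(acetoxymethyl)-12-((tert-butyldimethylsilyl)oxy)-10-methyl-8-(((Z)-2-methylbut-2-enoyl)oxy)dodeca-2,5,9-trien-4-yl 2-(bromomethyl)acrylate | C/C=C/[C@H](OC(=O)C(=C)CBr)/C=C(\COC(C)=O)C[C@H](OC(=O)/C(C)=C\C)/C=C(/C)CCO[Si](C)(C)C(C)(C)C | intermediate
19 | (1Z,4S,5Z)-2-(acetoxymethyl)-1-((2R)-4-(bromomethyl)-5-oxo-2,5-dihydrofuran-2-yl)-8-((tert-butyldimethylsilyl)oxy)-6-methylocta-1,5-dien-4-yl (Z)-2-methylbut-2-enoate | BrCC1=C[C@@H](/C=C(\COC(C)=O)C[C@H](OC(=O)/C(C)=C\C)/C=C(/C)CCO[Si](C)(C)C(C)(C)C)OC1=O | intermediate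
20 | (1Z,4S,5Z)-2-(acetoxymethyl)-1-((2R)-4-(bromomethyl)-5-oxo-2,5-dihydrofuran-2-yl)-8-hydroxy-6-methylocta-1,5-dien-4-yl (Z)-2-methylbut-2-enoate | BrCC1=C[C@@H](/C=C(\COC(C)=O)C[C@H](OC(=O)/C(C)=C\C)/C=C(/C)CCO)OC1=O | intermediate
21 | (1Z,4S,5Z)-2-(acetoxymethyl)-1-((2R)-4-(bromomethyl)-5-oxo-2,5-dihydrofuran-2-yl)-6-methyl-8-oxoocta-1,5-dien-4-yl (Z)-2-methylbut-2-enoate | BrCC1=C[C@@H](/C=C(\COC(C)=O)C[C@H](OC(=O)/C(C)=C\C)/C=C(/C)CC=O)OC1=O | intermediate
22 | allylchromium(III) dichloride derived from 21 (CrCl2 on C13 in place of Br) | Cl[Cr](Cl)CC1=C[C@@H](/C=C(\COC(C)=O)C[C@H](OC(=O)/C(C)=C\C)/C=C(/C)CC=O)OC1=O | intermediate (not isolated)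
23 | (3aR,4S,6Z,8S,10Z,11aR)-10-(acetoxymethyl)-4-hydroxy-6-methyl-3-methylidene-2-oxo-2,3,3a,4,5,8,9,11a-octahydrocyclodeca[b]furan-8-yl (Z)-2-methylbut-2-enoate (8-epi alcohol in germacrane numbering) | C=C1C(=O)O[C@@H]2/C=C(\COC(C)=O)C[C@H](OC(=O)/C(C)=C\C)/C=C(/C)C[C@H](O)[C@@H]12 | intermediate
24 | (3aS,6Z,8S,10Z,11aR)-10-(acetoxymethyl)-6-methyl-3-methylidene-2,4-dioxo-2,3,3a,4,5,8,9,11a-octahydrocyclodeca[b]furan-8-yl (Z)-2-methylbut-2-enoate | C=C1C(=O)O[C@@H]2/C=C(\COC(C)=O)C[C@H](OC(=O)/C(C)=C\C)/C=C(/C)CC(=O)[C@@H]12 | intermediate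
25 | (3aR,4R,6Z,8S,10Z,11aR)-10-(acetoxymethyl)-4-hydroxy-6-methyl-3-methylidene-2-oxo-2,3,3a,4,5,8,9,11a-octahydrocyclodeca[b]furan-8-yl (Z)-2-methylbut-2-enoate | C=C1C(=O)O[C@@H]2/C=C(\COC(C)=O)C[C@H](OC(=O)/C(C)=C\C)/C=C(/C)C[C@@H](O)[C@@H]12 | target

**Totals and risks**

Total step count: 18. Longest linear sequence: 18 steps (from 1).

Steps most likely to fail:

1. Step 16 (ring closure by C7–C8 allylation). Intermolecular allylation (oligomerisation), addition on the butenolide face syn to the side chain, or isomerisation of the aldehyde during the slow addition may outrun the closure. Fallback with a different nucleophile and activation mode: from alcohol 20, Pd(0)-catalysed stannylation of the allylic bromide with hexabutylditin should give the allylstannane alcohol F1; Dess–Martin oxidation gives the stannyl aldehyde F2; BF3·OEt2 in CH2Cl2 at −78 °C under high dilution then closes the ring by a Lewis-acid-promoted intramolecular allylstannane–aldehyde addition through an open transition state. The route is rejoined at 23 (either C8 epimer goes on into step 17; the 8R epimer would be 25 itself).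

2. Step 17 (C8 ketone). Enolisation at C7 of the keto lactone, leading to epimerisation or migration of the C11=C13 bond into conjugation, may consume material before the reduction. Fallback that avoids the ketone: from 23, Mitsunobu inversion with formic acid (PPh3, DIAD, THF, 0 °C) should give the inverted 8R formate F3, and the formate is cleaved selectively in the presence of the acetate and angelate with KHCO3 in MeOH at 0 °C, which rejoins the route at 25.

3. Step 13 (metathesis). Slow turnover at the electron-poor 1,1-disubstituted bromomethyl acrylate with catalyst decomposition, or loss of the allylic bromide (the same bromide is also the weak point of the acylation in step 12). Fallback that introduces the bromide after ring closure: from 16, DCC coupling with 2-(((triethylsilyl)oxy)methyl)acrylic acid gives the silyloxymethyl acrylate F4; ring-closing metathesis (Grubbs second-generation catalyst) gives the 3-(silyloxymethyl)butenolide F5; PPTS in MeOH removes only the triethylsilyl group to give the hydroxymethyl butenolide F6; Appel bromination (CBr4, PPh3, CH2Cl2, 0 °C) rejoins the route at 19.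

**Further compounds**

F1 | step 16 | (1Z,4S,5Z)-2-(acetoxymethyl)-8-hydroxy-6-methyl-1-((2R)-5-oxo-4-((tributylstannyl)methyl)-2,5-dihydrofuran-2-yl)octa-1,5-dien-4-yl (Z)-2-methylbut-2-enoate | CCCC[Sn](CCCC)(CCCC)CC1=C[C@@H](/C=C(\COC(C)=O)C[C@H](OC(=O)/C(C)=C\C)/C=C(/C)CCO)OC1=O
F2 | step 16 | (1Z,4S,5Z)-2-(acetoxymethyl)-6-methyl-8-oxo-1-((2R)-5-oxo-4-((tributylstannyl)methyl)-2,5-dihydrofuran-2-yl)octa-1,5-dien-4-yl (Z)-2-methylbut-2-enoate | CCCC[Sn](CCCC)(CCCC)CC1=C[C@@H](/C=C(\COC(C)=O)C[C@H](OC(=O)/C(C)=C\C)/C=C(/C)CC=O)OC1=O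
F3 | step 17 | (3aR,4R,6Z,8S,10Z,11aR)-10-(acetoxymethyl)-4-(formyloxy)-6-methyl-3-methylidene-2-oxo-2,3,3a,4,5,8,9,11a-octahydrocyclodeca[b]furan-8-yl (Z)-2-methylbut-2-enoate | C=C1C(=O)O[C@@H]2/C=C(\COC(C)=O)C[C@H](OC(=O)/C(C)=C\C)/C=C(/C)C[C@@H](OC=O)[C@@H]12
F4 | step 13 | (2E,4S,5Z,8S,9Z)-6-(acetoxymethyl)-12-((tert-butyldimethylsilyl)oxy)-10-methyl-8-(((Z)-2-methylbut-2-enoyl)oxy)dodeca-2,5,9-trien-4-yl 2-(((triethylsilyl)oxy)methyl)acrylate | C/C=C/[C@H](OC(=O)C(=C)CO[Si](CC)(CC)CC)/C=C(\COC(C)=O)C[C@H](OC(=O)/C(C)=C\C)/C=C(/C)CCO[Si](C)(C)C(C)(C)C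
F5 | step 13 | (1Z,4S,5Z)-2-(acetoxymethyl)-8-((tert-butyldimethylsilyl)oxy)-6-methyl-1-((2R)-5-oxo-4-(((triethylsilyl)oxy)methyl)-2,5-dihydrofuran-2-yl)octa-1,5-dien-4-yl (Z)-2-methylbut-2-enoate | CC[Si](CC)(CC)OCC1=C[C@@H](/C=C(\COC(C)=O)C[C@H](OC(=O)/C(C)=C\C)/C=C(/C)CCO[Si](C)(C)C(C)(C)C)OC1=O
F6 | step 13 | (1Z,4S,5Z)-2-(acetoxymethyl)-8-((tert-butyldimethylsilyl)oxy)-1-((2R)-4-(hydroxymethyl)-5-oxo-2,5-dihydrofuran-2-yl)-6-methylocta-1,5-dien-4-yl (Z)-2-methylbut-2-enoate | OCC1=C[C@@H](/C=C(\COC(C)=O)C[C@H](OC(=O)/C(C)=C\C)/C=C(/C)CCO[Si](C)(C)C(C)(C)C)OC1=O
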